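All runs come from a simulation with constants of no real substance, and the scatter is random.

Time against temperature is the question between the spring and midnight flasks, and the earlier runs price both.

| flask | solid substrate | reagent | free catalyst | temperature | remark | time |
|---|---|---|---|---|---|---|
| south | 1.1 M | 0.88 M | 8 mM | −16 °C | run made earlier |  |
| north | 1.8 M | 0.88 M | 8 mM | −8 °C | run made earlier |  |
| north-east | 0.80 M | 0.88 M | 12 mM | −16 °C | run made earlier |  |
| spring | 0.80 M | 0.880 M | 8.0 mM | −5 °C |  | 10 d |
| midnight | 0.80 M | 0.880 M | 8.0 mM | −20 °C |  | 30 d |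

| run | time / d | product / % | solid substrate / % |
|---|---|---|---|
| south | 2.50 | 12.8 | 71.6 |
| south | 8.00 | 46.2 | 26.1 |
| south | 15.0 | 74.0 | 1.4 |
| south | 20.0 | 77.5 | 0.8 |
| south | 30.0 | 79.1 | 0.6 |
| north | 1.25 | 4.4 | 90.2 |
| north | 4.00 | 16.8 | 73.4 |
| north | 8.00 | 34.2 | 50.1 |
| north | 12.0 | 45.1 | 34.2 |
| north | 15.0 | 46.6 | 25.5 |
| north-east | 6.00 | 57.9 | 19.0 |
| north-east | 12.0 | 89.5 | 0 |
| north-east | 20.0 | 96.1 | 0.2 |
| north-east | 25.0 | 97.6 | 1.9 |
| north-east | 30.0 | 98.2 | 0 |

(standard deviation of a reading: 1 percentage point)

- given per volume of solution although it is solid: solid substrate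
- at the start none of the solid substrate is in solution
- what has only dissolved of solid substrate counts as not reacted

- the winner by amount of product, in percent of the solid substrate charged; "neither" if no more than 2 percentage points parts them (spring / midnight / neither)
- how much product is there at the end, in percent of the solid substrate charged: spring
- how much product is there at the end, in percent of the solid substrate charged: midnight

Over their first intervals, solid substrate leaves at 0.125 M d⁻¹ in the south run at −16 °C and at 0.141 M d⁻¹ in the north run at −8 °C. The two lie within a factor 1.13 although charge and temperature both differ, so I take the north rate for both new flasks, where solid substrate at 0.80 M against reagent at 0.880 M is the limiting charge (limiting reagent):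

feed time = 0.80 M / 0.141 M d⁻¹ = 5.67 d

I carry this, the charge of solid substrate over its early loss rate. The other time is the asked one, and between them lies the window for finishing the dissolved substrate:

midnight 24.3 d, spring 4.33 d, ratio 5.61

Against that stands warmth. Product per day over dissolved substrate times reagent reads 8.03 × 10⁻⁶ M⁻¹ s⁻¹ in the south run and 9.38 × 10⁻⁶ M⁻¹ s⁻¹ in the north run, both carrying the scatter. Stretched from −20 °C to −5 °C, that is a factor 1.34. The window ratio is larger, so I expect midnight to give more.

The forecast says midnight, with spring 87% (80% to 92%) and midnight 94% (89% to 97%): “Time beats warmth.”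

The flasks give spring 89.1% and midnight 96.4%, so midnight leads by 7.3 percentage points.

    solid substrate ⇌ starting material, rate k1*(cs1 - [starting material]) while solid is left; crystals form when [starting material] > cs1 (solubility = 0.650 M, k = 2.50 × 10⁻⁶ s⁻¹)
    reagent + catalyst intermediate A ⇌ catalyst intermediate B (K = 1.40 M⁻¹, k = 8.80 × 10⁻⁴ M⁻¹ s⁻¹, Ea = 53.0 kJ mol⁻¹, ΔH = −4.00 kJ mol⁻¹)
    starting material + free catalyst ⇌ catalyst intermediate A (K = 1.50 M⁻¹, k = 0.00150 M⁻¹ s⁻¹, Ea = 60.0 kJ mol⁻¹, ΔH = −29.0 kJ mol⁻¹)
    catalyst intermediate B → free catalyst + product (k = 0.00590 s⁻¹, Ea = 63.0 kJ mol⁻¹)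
    (constants at −20 °C)

At 5.00 d spring holds 26.9% of its solid substrate where the feed time put 11.8%, so its mean loss of 0.117 M d⁻¹ up to then is lower than the north rate of 0.141 M d⁻¹. At 3.31 d spring makes starting material 1.15 times as fast as it uses it up, each step taken net.

Spring read at 2.50 d sits inside the feed time, which gives 44.1% of the solid substrate gone. The flask has lost 38.4% of it and holds 23.7% product.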